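(The runs were computed with constants of no real substance, and the scatter is random.)

A leftover is where we begin: starting material still in a flask at its last reading has not yet been divided, so the readings can show how it divides without showing how far that flask has gone.

| setting | Monday's | Saturday's | Wednesday's | blue | ochre | green |
|---|---|---|---|---|---|---|
| starting material | 0.050 M | 0.050 M | 0.075 M | 0.050 M | 0.050 M | 0.050 M |
| first nucleophile | 0.050 M | 0.050 M | 0.050 M | 0.0500 M | 0.0500 M | 0.0500 M |
| second nucleophile | 0.034 M | 0.075 M | 0.050 M | 0.0500 M | 0.0500 M | 0.0500 M |
| temperature | 116 °C | 130 °C | 116 °C | 110 °C |  | 135 °C |
| remark | run made earlier | run made earlier | run made earlier |  | at 110 °C until 40 min, from then on at 135 °C |  |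
| time |  |  |  | 2.0 h | 2.0 h | 2.0 h |

Monday's run (percent of the starting material charged)

| time / h | target / % | other capture product / % |
|---|---|---|
| 0.200 | 3.9 | 0.9 |
| 0.333 | 5.9 | 2.1 |
| 0.667 | 11.2 | 3.9 |
| 1.33 | 20.5 | 7.4 |
| 2.50 | 32.2 | 9.9 |

Saturday's run (percent of the starting material charged)

| time / min | target / % | other capture product / % |
|---|---|---|
| 4.00 | 3.2 | 2.8 |
| 15.0 | 11.5 | 6.8 |
| 20.0 | 13.4 | 10.1 |
| 30.0 | 18.0 | 12.6 |
| 60.0 | 26.5 | 20.5 |

Wednesday's run (percent of the starting material charged)

| time / h | target / % | other capture product / % |
|---|---|---|
| 0.200 | 2.5 | 1.7 |
| 0.333 | 5.8 | 1.3 |
| 0.667 | 11.1 | 3.7 |
| 1.33 | 18.9 | 8.1 |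
| 2.50 | 29.0 | 14.1 |

(readings scatter by 0.5 percentage points)

- in percentages every species weighs as the starting material in it: one side product counts as two
- a reading or a percentage of target counts all its forms, free or not

* the best flask by share of target in all that became target or other capture product or solvolysis product or over-reaction product or side product; "all alike" if 1.5 percentage points covers them all (blue / ochre / green / all alike)
* share of target in all that became target or other capture product or solvolysis product or over-reaction product or side product, blue
* share of target in all that became target or other capture product or solvolysis product or over-reaction product or side product, ochre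
* share of target in all that became target or other capture product or solvolysis product or over-reaction product or side product, green

Suppose the two nucleophiles compete for the same thing. If we divide the rate of making target by the rate of making other capture product, time drops out, and our bench rule follows: at one temperature, target over other capture product equals a constant times first nucleophile over second nucleophile. Saturday's last reading, at 130 °C, gives that constant as 1.94. We call it the split factor, a selectivity factor: target made per other capture product when the nucleophiles stand equal. Wednesday's last reading gives 2.06 and Monday's 2.21, both at 116 °C. At equal charges, as in blue, ochre and green, the rule puts target at 66.0% of the two capture products.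

The rule uses charges, though, and capture consumes nucleophile. Counting fractions of each charge, Saturday's readings leave at most 0.735 of the first nucleophile and 0.863 of the second, so by this count their ratio stands at 0.851 of its starting value. Saturday's target per other capture product, read over the last interval against the first 30.0 min, stands lower, at 0.753 of its earlier value, though this is a reading built from differences of scattered readings. That is the border: in a deep flask we expect some target to be lost as well, and the asked share to lie below the rule's figure.

The forecast picks blue, with 64% for blue, 48% for ochre and 46% for green: “Blue reaches only about 24% conversion, so its share stays near 64%.”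

The flasks give 62.7% for blue, 44.3% for ochre and 41.2% for green, so blue is best, and the forecast stands within its tolerance.

    starting material → intermediate (k = 0.170 h⁻¹, Ea = 113 kJ mol⁻¹)
    first nucleophile + intermediate → target (k = 8600 L mol⁻¹ h⁻¹, Ea = 57.0 kJ mol⁻¹)
    second nucleophile + intermediate → other capture product (k = 3100 L mol⁻¹ h⁻¹, Ea = 69.0 kJ mol⁻¹)
    intermediate → solvolysis product (k = 73.0 h⁻¹, Ea = 109 kJ mol⁻¹)
    crystals ⇌ target, rate k5*(cs5 - [target]) while solid is left; crystals form when [target] > cs5 (solubility = 17.0 mM, k = 13.0 h⁻¹)
    second nucleophile + target → over-reaction product (k = 0.300 L mol⁻¹ h⁻¹, Ea = 109 kJ mol⁻¹)
    starting material + intermediate → side product (k = 2.20 L mol⁻¹ h⁻¹, Ea = 82.0 kJ mol⁻¹)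
    (constants at 110 °C)

Green's target of 39.1% includes 5.04% as crystals, which barely move its share. Counting green's over-reaction product back as target gives 1.92 per other capture product, against the split factor's 1.94. A neighbouring flask is green with 0.20 M of second nucleophile. There the rule says 0.485, and that flask, its over-reaction product counted back in the same way, gives 0.510, with its share of target at 15.7%.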